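**Remark on the chemistry (assumptions).** The target has no stereocentre (it is achiral), so no enantiocontrol is needed. The stereocentres of 10, 12, 14, 18 and 19 are transient and are carried as mixtures. The benzofuran-2,6-dione drawn is taken as the stable tautomer of the oxidised system, since the 4'-quinoid/6-hydroxy form is related to it by proton transfer only.

## Retrosynthetic overview

1. Target 20 ⇐ dehydrogenation (C3–H and O6–H) of the 3-arylbenzofuran-2(3H)-one 19; the quinone methide (C3=C3a through to C6=O) is unveiled last.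
2. Lactone ring (bonds C3–C2 and C2–O1) ⇐ formal [4+1] of an isocyanide (donor of C2) onto o-quinone methide 16, which already holds O1–C7a–C3a=C3(Ar).
3. Carbocycle C3a–C4(Ph)–C5(OMe)–C6(O)–C7(Ph)–C7a ⇐ strain-releasing 4π ring opening/6π ring closure of 4-allenylcyclobutenone 14 (new bond C7a–C3a); all six ring substituents come from the four-membered ring and the allene.
4. 14 ⇐ propargyl isomer 12 ⇐ squarate-derived dione 4 + 1,3-diarylpropyne 7 (allenyltitanium SE2' addition, then O-methylation, which becomes the C5 methoxy group).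
5. Ring order: cyclobutene (purchased) → six-membered carbocycle → lactone, the last two in one flask.

Key step: step 5

## Route

**Step 1**
Reactants: 1 3,4-diisopropoxycyclobut-3-ene-1,2-dione (diisopropyl squarate); 2 phenyllithium
Product: 4 3-isopropoxy-4-phenylcyclobut-3-ene-1,2-dione, via hydroxycyclobutenone 3 (not isolated)
Conditions: PhLi (1.05 equiv), THF, −78 °C; then 12 M HCl, CH2Cl2, rt
Reagents that add atoms: phenyllithium (2), [Li]c1ccccc1
Why: 1,2-addition of the aryllithium to one squarate carbonyl, then acid-promoted allylic transposition of the hydroxyl with loss of isopropanol, is the standard entry to 3-alkoxy-4-arylcyclobutenediones.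

**Step 2**
Reactants: 5 1-iodo-4-isopropoxybenzene; 6 prop-2-yn-1-ylbenzene (3-phenyl-1-propyne)
Product: 7 1-isopropoxy-4-(3-phenylprop-1-yn-1-yl)benzene
Conditions: Pd(PPh3)2Cl2 (2 mol%), CuI (4 mol%), Et3N, THF, rt
Reagents that add atoms: none
Why: Sonogashira coupling of an aryl iodide proceeds at room temperature, mild enough to leave the propargylic CH2 unisomerised.

**Step 3**
Reactants: 7 1-isopropoxy-4-(3-phenylprop-1-yn-1-yl)benzene; 4 3-isopropoxy-4-phenylcyclobut-3-ene-1,2-dione
Product: 10 4-hydroxy-3-isopropoxy-4-[3-(4-isopropoxyphenyl)-1-phenylprop-2-yn-1-yl]-2-phenylcyclobut-2-en-1-one, via propargyllithium 8 (not isolated), via allenyltitanium 9 (not isolated)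
Conditions: n-BuLi (1.05 equiv), THF, −78 °C; ClTi(OiPr)3 (1.1 equiv), −78 °C; then 4, −78 → −20 °C; aq NH4Cl
Reagents that add atoms: none
Why: Deprotonation of the doubly activated CH2 and transmetalation give an allenyltitanium (Ti on the aryl-bearing carbon) that should add by SE2' through its CH(Ph) terminus to the more electrophilic C2 carbonyl of 4 (not the vinylogous ester carbonyl), giving the homopropargylic alcohol; the two new stereocentres form without control and are destroyed in step 5.

**Step 4**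
Reactants: 10 4-hydroxy-3-isopropoxy-4-[3-(4-isopropoxyphenyl)-1-phenylprop-2-yn-1-yl]-2-phenylcyclobut-2-en-1-one; 11 iodomethane
Product: 12 3-isopropoxy-4-[3-(4-isopropoxyphenyl)-1-phenylprop-2-yn-1-yl]-4-methoxy-2-phenylcyclobut-2-en-1-one
Conditions: MeI (excess), Ag2O, CaSO4, MeCN, rt, dark
Reagents that add atoms: iodomethane (11), CI
Why: Purdie-type O-methylation of the tertiary 4-hydroxycyclobutenone under essentially non-basic conditions installs the future C5 methoxy group and blocks the quinone-forming pathway open to a free 4-hydroxyl.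

**Step 5 (key step)**
Reactants: 12 3-isopropoxy-4-[3-(4-isopropoxyphenyl)-1-phenylprop-2-yn-1-yl]-4-methoxy-2-phenylcyclobut-2-en-1-one; 13 tert-butyl isocyanide
Product: 18 rac-6-isopropoxy-3-(4-isopropoxyphenyl)-5-methoxy-4,7-diphenylbenzofuran-2(3H)-one, via allenylcyclobutenone 14 (not isolated), via dienylketene 15 (not isolated), via o-quinone methide 16 (not isolated), via aminobenzofuran 17 (not isolated)
Conditions: DBU (0.2 equiv), PhMe, rt; then t-BuNC (3 equiv), 110 °C, sealed tube; then 2 M HCl, THF, 60 °C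
Reagents that add atoms: tert-butyl isocyanide (13), [C-]#[N+]C(C)(C)C; water, O
Why: DBU shifts the benzylic/propargylic proton to give the conjugated allene 14 (the known 1,3-diarylpropyne-to-allene isomerisation), and on heating the cyclobutenone opens by conrotatory 4π ring opening to dienylketene 15, whose 6π-electrocyclisation joins the ketene carbon (future C7a) to the central allene carbon (future C3a) and closes the carbocycle as o-quinone methide 16. This is the known ring expansion of 4-allenylcyclobutenones to o-quinone methides (Moore rearrangement), driven by release of the four-ring strain. The lactone ring is closed by a formal [4+1]: the isocyanide carbon adds to the exocyclic benzylidene carbon (future C3) and the resulting phenoxide oxygen closes 5-exo onto the nitrilium carbon (O1–C2), the known o-quinone methide/isocyanide route to 2-aminobenzofurans. Aqueous acid then hydrolyses the ketene N,O-acetal 17 to the lactone with loss of tert-butylamine. The only stereocentre formed (C3) is racemic and is erased in step 7. The step needs the allenyl group to rotate inward on ring opening, which the outward preference of the 4-methoxy donor secures, and it needs the isocyanide to attack the exocyclic carbon, which is the only position whose attack restores the arene; the electrocyclisation has no regiochemical alternative because every ring position is already assigned.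

**Step 6**
Reactants: 18 rac-6-isopropoxy-3-(4-isopropoxyphenyl)-5-methoxy-4,7-diphenylbenzofuran-2(3H)-one
Product: 19 rac-6-hydroxy-3-(4-hydroxyphenyl)-5-methoxy-4,7-diphenylbenzofuran-2(3H)-one
Conditions: BCl3 (6 equiv), CH2Cl2, −78 → 0 °C; then H2O
Reagents that add atoms: none
Why: Lewis-acid dealkylation with BCl3 cleaves aryl isopropyl ethers much faster than aryl methyl ethers at low temperature, and the lactone is inert to it.

**Step 7**
Reactants: 19 rac-6-hydroxy-3-(4-hydroxyphenyl)-5-methoxy-4,7-diphenylbenzofuran-2(3H)-one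
Product: 20 3-(4-hydroxyphenyl)-5-methoxy-4,7-diphenylbenzofuran-2,6-dione (target)
Conditions: DDQ (1.05 equiv), 1,4-dioxane, rt
Reagents that add atoms: none
Why: DDQ dehydrogenation of the p-hydroxybenzylic C3–H (C3a is para to C6–OH) should give the extended p-quinone methide, erasing the C3 stereocentre, with proton transfer settling the stable 2,6-dione tautomer.

## Compound list

1 | 3,4-diisopropoxycyclobut-3-ene-1,2-dione (diisopropyl squarate) | CC(C)OC1=C(OC(C)C)C(=O)C1=O | starting material
2 | phenyllithium | [Li]c1ccccc1 | starting material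
3 | 4-hydroxy-2,3-diisopropoxy-4-phenylcyclobut-2-en-1-one | CC(C)OC1=C(OC(C)C)C(O)(c2ccccc2)C1=O | intermediate
4 | 3-isopropoxy-4-phenylcyclobut-3-ene-1,2-dione | CC(C)OC1=C(c2ccccc2)C(=O)C1=O | intermediate
5 | 1-iodo-4-isopropoxybenzene | CC(C)Oc1ccc(I)cc1 | starting material
6 | prop-2-yn-1-ylbenzene (3-phenyl-1-propyne) | C#CCc1ccccc1 | starting material
7 | 1-isopropoxy-4-(3-phenylprop-1-yn-1-yl)benzene | CC(C)Oc1ccc(cc1)C#CCc1ccccc1 | intermediate
8 | [3-(4-isopropoxyphenyl)-1-phenylprop-2-yn-1-yl]lithium (propargyl/allenyl anion) | [Li]C(C#Cc1ccc(OC(C)C)cc1)c1ccccc1 | intermediate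
9 | triisopropoxy[1-(4-isopropoxyphenyl)-3-phenylpropa-1,2-dien-1-yl]titanium | CC(C)Oc1ccc(cc1)C(=C=Cc1ccccc1)[Ti](OC(C)C)(OC(C)C)OC(C)C | intermediate
10 | 4-hydroxy-3-isopropoxy-4-[3-(4-isopropoxyphenyl)-1-phenylprop-2-yn-1-yl]-2-phenylcyclobut-2-en-1-one (diastereomer mixture) | CC(C)OC1=C(c2ccccc2)C(=O)C1(O)C(c1ccccc1)C#Cc1ccc(OC(C)C)cc1 | intermediate
11 | iodomethane | CI | starting material
12 | 3-isopropoxy-4-[3-(4-isopropoxyphenyl)-1-phenylprop-2-yn-1-yl]-4-methoxy-2-phenylcyclobut-2-en-1-one (diastereomer mixture) | CC(C)OC1=C(c2ccccc2)C(=O)C1(OC)C(c1ccccc1)C#Cc1ccc(OC(C)C)cc1 | intermediate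
13 | tert-butyl isocyanide | [C-]#[N+]C(C)(C)C | starting material
14 | 3-isopropoxy-4-[3-(4-isopropoxyphenyl)-1-phenylpropa-1,2-dien-1-yl]-4-methoxy-2-phenylcyclobut-2-en-1-one | CC(C)OC1=C(c2ccccc2)C(=O)C1(OC)C(c1ccccc1)=C=Cc1ccc(OC(C)C)cc1 | intermediate
15 | (3Z)-3-isopropoxy-7-(4-isopropoxyphenyl)-4-methoxy-2,5-diphenylhepta-1,3,5,6-tetraen-1-one (dienylketene) | O=C=C(c1ccccc1)/C(OC(C)C)=C(/OC)C(c1ccccc1)=C=Cc1ccc(OC(C)C)cc1 | intermediate
16 | 3-isopropoxy-6-(4-isopropoxybenzylidene)-4-methoxy-2,5-diphenylcyclohexa-2,4-dien-1-one (o-quinone methide, E/Z not defined) | O=C1C(c2ccccc2)=C(OC(C)C)C(OC)=C(c2ccccc2)C1=Cc1ccc(OC(C)C)cc1 | intermediate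
17 | N-tert-butyl-6-isopropoxy-3-(4-isopropoxyphenyl)-5-methoxy-4,7-diphenylbenzofuran-2-amine | CC(C)(C)Nc1oc2c(-c3ccccc3)c(OC(C)C)c(OC)c(-c3ccccc3)c2c1-c1ccc(OC(C)C)cc1 | intermediate
18 | rac-6-isopropoxy-3-(4-isopropoxyphenyl)-5-methoxy-4,7-diphenylbenzofuran-2(3H)-one | O=C1Oc2c(-c3ccccc3)c(OC(C)C)c(OC)c(-c3ccccc3)c2C1c1ccc(OC(C)C)cc1 | intermediate
19 | rac-6-hydroxy-3-(4-hydroxyphenyl)-5-methoxy-4,7-diphenylbenzofuran-2(3H)-one | O=C1Oc2c(-c3ccccc3)c(O)c(OC)c(-c3ccccc3)c2C1c1ccc(O)cc1 | intermediate
20 | 3-(4-hydroxyphenyl)-5-methoxy-4,7-diphenylbenzofuran-2,6-dione | COC1=C(c2ccccc2)C2=C(c3ccc(O)cc3)C(=O)OC2=C(c2ccccc2)C1=O | target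

## Summary and risks

Total step count: 7. Longest linear sequence: 6 steps (1 → 3 → 4 → 5 → 6 → 7, or 2 → 3 → 4 → 5 → 6 → 7).

**Step 5 (key step).** Two processes may spoil it. The propargyl anion formed by DBU may expel the neighbouring methoxide (E1cB) instead of being reprotonated to the allene. The o-quinone methide may also decay by oligomerisation faster than the isocyanide captures it. The fallback sets out from 4 and returns at 19; it builds the arene by the alkenyl variant of the cyclobutenone ring expansion and closes the lactone by Friedel–Crafts alkylation/lactonisation. 1-Phenylvinyllithium (from (1-bromovinyl)benzene and t-BuLi, THF, −78 °C) is added to 4 and the alkoxide is quenched with MeOTf to give 3-isopropoxy-4-methoxy-2-phenyl-4-(1-phenylethenyl)cyclobut-2-en-1-one F1. Heating F1 in toluene at 110 °C (4π opening, 6π closure, tautomerisation) should give 3-isopropoxy-4-methoxy-2,5-diphenylphenol F2, whose only free ring position is the future C3a. Condensation of F2 with 4-hydroxymandelic acid (TsOH, 1,2-dichloroethane, 80 °C) should give rac-3-(4-hydroxyphenyl)-6-isopropoxy-5-methoxy-4,7-diphenylbenzofuran-2(3H)-one F3. BCl3 as in step 6 then gives 19.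

**Step 3.** The ambident propargyl/allenyl metal may attack through its aryl-bearing terminus, or may add only sluggishly to the hindered ketone. The fallback sets out from 4 and returns at 14, which is then heated with t-BuNC and hydrolysed as in step 5 with the DBU stage omitted; it forms the C–C(sp) bond first and makes the allene by palladium-catalysed SN2' arylation.
- 4-Isopropoxybenzaldehyde and ethynylmagnesium bromide give 1-(4-isopropoxyphenyl)prop-2-yn-1-ol F4.
- TBSCl/imidazole gives its silyl ether tert-butyl{[1-(4-isopropoxyphenyl)prop-2-yn-1-yl]oxy}dimethylsilane F5.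
- The lithium acetylide of F5 (n-BuLi, THF, −78 °C) is added to 4 and quenched with MeOTf to give 4-{3-[(tert-butyldimethylsilyl)oxy]-3-(4-isopropoxyphenyl)prop-1-yn-1-yl}-3-isopropoxy-4-methoxy-2-phenylcyclobut-2-en-1-one F6.
- HF·pyridine gives 4-[3-hydroxy-3-(4-isopropoxyphenyl)prop-1-yn-1-yl]-3-isopropoxy-4-methoxy-2-phenylcyclobut-2-en-1-one F7.
- ClCO2Me/pyridine gives 1-(4-isopropoxyphenyl)-3-(2-isopropoxy-1-methoxy-4-oxo-3-phenylcyclobut-2-en-1-yl)prop-2-yn-1-yl methyl carbonate F8.
- Pd(PPh3)4 and PhB(OH)2 (THF, rt) should convert F8 to 14 through the σ-allenylpalladium intermediate.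

**Step 6.** Once O6 is bound to boron, neighbouring-group-assisted cleavage may remove the C5 methyl ether together with the isopropyl groups. The fallback sets out from 18 and returns at 20; it accepts global dealkylation and restores the methyl group at the end by a regioselective methylation. BBr3 (CH2Cl2, −78 °C → rt) gives rac-5,6-dihydroxy-3-(4-hydroxyphenyl)-4,7-diphenylbenzofuran-2(3H)-one F9. DDQ (dioxane, rt) gives 5-hydroxy-3-(4-hydroxyphenyl)-4,7-diphenylbenzofuran-2,6-dione F10. One equivalent of TMSCHN2 (toluene/MeOH, 0 °C) should methylate only the acidic enolic 5-OH (a vinylogous acid next to C6=O) and not the 4'-phenol, giving 20.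

## Further compounds

F1 | step 5 | 3-isopropoxy-4-methoxy-2-phenyl-4-(1-phenylethenyl)cyclobut-2-en-1-one | CC(C)OC1=C(c2ccccc2)C(=O)C1(OC)C(=C)c1ccccc1
F2 | step 5 | 3-isopropoxy-4-methoxy-2,5-diphenylphenol | CC(C)Oc1c(OC)c(-c2ccccc2)cc(O)c1-c1ccccc1
F3 | step 5 | rac-3-(4-hydroxyphenyl)-6-isopropoxy-5-methoxy-4,7-diphenylbenzofuran-2(3H)-one | O=C1Oc2c(-c3ccccc3)c(OC(C)C)c(OC)c(-c3ccccc3)c2C1c1ccc(O)cc1
F4 | step 3 | 1-(4-isopropoxyphenyl)prop-2-yn-1-ol | CC(C)Oc1ccc(cc1)C(O)C#C
F5 | step 3 | tert-butyl{[1-(4-isopropoxyphenyl)prop-2-yn-1-yl]oxy}dimethylsilane | CC(C)Oc1ccc(cc1)C(O[Si](C)(C)C(C)(C)C)C#C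
F6 | step 3 | 4-{3-[(tert-butyldimethylsilyl)oxy]-3-(4-isopropoxyphenyl)prop-1-yn-1-yl}-3-isopropoxy-4-methoxy-2-phenylcyclobut-2-en-1-one | CC(C)OC1=C(c2ccccc2)C(=O)C1(OC)C#CC(O[Si](C)(C)C(C)(C)C)c1ccc(OC(C)C)cc1
F7 | step 3 | 4-[3-hydroxy-3-(4-isopropoxyphenyl)prop-1-yn-1-yl]-3-isopropoxy-4-methoxy-2-phenylcyclobut-2-en-1-one | CC(C)OC1=C(c2ccccc2)C(=O)C1(OC)C#CC(O)c1ccc(OC(C)C)cc1
F8 | step 3 | 1-(4-isopropoxyphenyl)-3-(2-isopropoxy-1-methoxy-4-oxo-3-phenylcyclobut-2-en-1-yl)prop-2-yn-1-yl methyl carbonate | CC(C)OC1=C(c2ccccc2)C(=O)C1(OC)C#CC(OC(=O)OC)c1ccc(OC(C)C)cc1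
F9 | step 6 | rac-5,6-dihydroxy-3-(4-hydroxyphenyl)-4,7-diphenylbenzofuran-2(3H)-one | O=C1Oc2c(-c3ccccc3)c(O)c(O)c(-c3ccccc3)c2C1c1ccc(O)cc1
F10 | step 6 | 5-hydroxy-3-(4-hydroxyphenyl)-4,7-diphenylbenzofuran-2,6-dione | OC1=C(c2ccccc2)C2=C(c3ccc(O)cc3)C(=O)OC2=C(c2ccccc2)C1=O
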